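**Assumption:** the target has no stereocentres, so "single enantiomer" does not apply; the only stereo-element is the (E)-enone, which is set in Step 5. The route is proposed from general precedent and has not been run.

## Retrosynthetic overview
1. Target 11 ⇒ aromatic Claisen rearrangement of the 4-O-prenyl chalcone 10. C3 carries OH and the para position C1 carries the enone, so C5 is the only site that can accept the 1,1-dimethylallyl group.
2. Chalcone 10 ⇒ Claisen–Schmidt condensation of aldehyde 8 with 4'-hydroxyacetophenone 9, giving the (E)-alkene.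
3. Aldehyde 8 ⇒ pKa-selective 4-O-prenylation of 3,4-dihydroxy-2-methoxybenzaldehyde 6.
4. Aldehyde 6 ⇒ 2,3,4-trihydroxybenzaldehyde 1 by 3,4-bis-MOM protection (chelated 2-OH left free), 2-O-methylation and MOM removal.
5. No rings are formed; both benzene rings are bought.

## Route

**Step 1**
Reactants: 1, 2,3,4-trihydroxybenzaldehyde; 2, chloromethyl methyl ether (MOMCl)
Product: 3, 2-hydroxy-3,4-bis(methoxymethoxy)benzaldehyde
Conditions: MOMCl (2.2 equiv), i-Pr2NEt (2.5 equiv), CH2Cl2/DMF, 0 °C → rt
Reagents that add atoms: MOMCl, COCCl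
Why: O-alkylation (MOM ether formation) occurs at the two non-chelated phenols, while the 2-OH is hydrogen-bonded to the aldehyde and is the least nucleophilic.

**Step 2**
Reactants: 3, 2-hydroxy-3,4-bis(methoxymethoxy)benzaldehyde; 4, iodomethane
Product: 5, 2-methoxy-3,4-bis(methoxymethoxy)benzaldehyde
Conditions: MeI (1.5 equiv), K2CO3, DMF, rt
Reagents that add atoms: iodomethane, CI
Why: Williamson methylation of the only remaining phenol; MOM ethers and the non-enolisable aldehyde are inert to K2CO3/MeI.

**Step 3**
Reactants: 5, 2-methoxy-3,4-bis(methoxymethoxy)benzaldehyde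
Product: 6, 3,4-dihydroxy-2-methoxybenzaldehyde
Conditions: 3 M aq HCl, MeOH, 50 °C
Reagents that add atoms: none
Why: Acid-catalysed acetal hydrolysis removes both MOM groups; the aryl methyl ether and the aldehyde survive (any dimethyl acetal reverts on aqueous work-up).

**Step 4**
Reactants: 6, 3,4-dihydroxy-2-methoxybenzaldehyde; 7, prenyl bromide (1-bromo-3-methylbut-2-ene)
Product: 8, 3-hydroxy-2-methoxy-4-[(3-methylbut-2-en-1-yl)oxy]benzaldehyde
Conditions: prenyl bromide (1.05 equiv), NaHCO3 (1.5 equiv), NaI (cat.), DMF, 40 °C
Reagents that add atoms: prenyl bromide, CC(C)=CCBr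
Why: Regioselective Williamson etherification; a weak base ionises only the 4-OH, which is para to the aldehyde and far more acidic than the hindered 3-OH (same logic as 4-O-alkylation of protocatechualdehyde).

**Step 5**
Reactants: 8, 3-hydroxy-2-methoxy-4-(prenyloxy)benzaldehyde; 9, 4'-hydroxyacetophenone
Product: 10, (E)-3-[3-hydroxy-2-methoxy-4-(prenyloxy)phenyl]-1-(4-hydroxyphenyl)prop-2-en-1-one
Conditions: 50% aq KOH (ca. 10 equiv), EtOH, rt, 48 h, Ar; then AcOH/sat. NH4Cl to pH ~6 at 0 °C
Reagents that add atoms: none
Why: Claisen–Schmidt aldol condensation with E1cB dehydration gives the thermodynamic (E)-enone. The aldehyde cannot enolise, its phenoxide is meta to CHO and so does not deactivate it, and the prenyl ether is stable to base and to the mild cold quench.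

**Step 6**
Reactants: 10, (E)-3-[3-hydroxy-2-methoxy-4-(prenyloxy)phenyl]-1-(4-hydroxyphenyl)prop-2-en-1-one
Product: 11, (E)-3-[3,4-dihydroxy-2-methoxy-5-(2-methylbut-3-en-2-yl)phenyl]-1-(4-hydroxyphenyl)prop-2-en-1-one (target)
Conditions: degassed EtOH/H2O (4:1), sealed tube, 130 °C, Ar, 8–16 h
Reagents that add atoms: none
Why: Protic-solvent-accelerated aromatic Claisen ([3,3]-sigmatropic) rearrangement transfers the prenyl group with allylic inversion to C5, the only free ortho position, and tautomerisation restores the phenol. The (E)-enone is the thermodynamic isomer and is retained; no stereocentre is created.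

## Compound list
1 | 2,3,4-trihydroxybenzaldehyde | O=Cc1ccc(O)c(O)c1O | starting material
2 | chloromethyl methyl ether (MOMCl) | COCCl | starting material (reagent)
3 | 2-hydroxy-3,4-bis(methoxymethoxy)benzaldehyde | O=Cc1ccc(OCOC)c(OCOC)c1O | intermediate
4 | iodomethane | CI | starting material (reagent)
5 | 2-methoxy-3,4-bis(methoxymethoxy)benzaldehyde | O=Cc1ccc(OCOC)c(OCOC)c1OC | intermediate
6 | 3,4-dihydroxy-2-methoxybenzaldehyde | O=Cc1ccc(O)c(O)c1OC | intermediate
7 | prenyl bromide (1-bromo-3-methylbut-2-ene) | CC(C)=CCBr | starting material (reagent)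
8 | 3-hydroxy-2-methoxy-4-[(3-methylbut-2-en-1-yl)oxy]benzaldehyde | O=Cc1ccc(OCC=C(C)C)c(O)c1OC | intermediate
9 | 4'-hydroxyacetophenone | CC(=O)c1ccc(O)cc1 | starting material
10 | (E)-3-[3-hydroxy-2-methoxy-4-(prenyloxy)phenyl]-1-(4-hydroxyphenyl)prop-2-en-1-one | O=C(/C=C/c1ccc(OCC=C(C)C)c(O)c1OC)c1ccc(O)cc1 | intermediate
11 | (E)-3-[3,4-dihydroxy-2-methoxy-5-(2-methylbut-3-en-2-yl)phenyl]-1-(4-hydroxyphenyl)prop-2-en-1-one | C=CC(C)(C)c1cc(/C=C/C(=O)c2ccc(O)cc2)c(OC)c(O)c1O | target

## Summary
Total steps: 6. Longest linear sequence: 6 (fully linear from 1; 9 enters at Step 5).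

Steps most likely to fail, with fallbacks:
1. **Step 6 (Claisen rearrangement).** Risks are de-prenylation, cyclisation of the product to a dihydrobenzofuran, and catechol oxidation. Fallback: drop the sigmatropic approach. Brominate aldehyde 6 at C5 (ortho to 4-OH, para to OMe), protect the phenols, and install the 1,1-dimethylallyl group by a γ-selective Pd-catalysed Suzuki–Miyaura coupling with prenyl-Bpin. Then condense and deprotect.
2. **Step 5 (Claisen–Schmidt with two free phenols).** The phenoxide of 9 enolises sluggishly and the electron-rich phenoxides can air-oxidise. Fallback: form the enone by Wittig olefination of 8 with the stabilised ylide from 2-bromo-4'-hydroxyacetophenone and PPh3 (neutral conditions, E-selective).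
3. **Step 4 (mono-prenylation at O-4).** Risks are bis- or 3-O-alkylation. Fallback: reorder the differentiation. Prenylate the most acidic 4-OH of 1 first, MOM-protect the 3-OH (chelated 2-OH untouched), methylate the 2-OH, carry the 3-O-MOM through condensation and rearrangement, and remove it last with mild acid.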